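**Strategy.** Ring A (C1–C5, C10) carries its C3 oxygen 1,4 to the quaternary, formyl-bearing C10. This is the retron of a Diels–Alder reaction between a 2-siloxy diene (C2=C3–C4=C5) and an α-substituted acrolein (C1=C10–C20). Tethering both through C6–C8–C9 of a preformed bicyclo[3.2.1]octane (rings C and D) makes the cycloaddition intramolecular: one operation forms C1–C2 and C5–C10, closes rings A and B, and sets C5 and the quaternary C10. The precursor is a 6-methylidenebicyclo[3.2.1]octane carrying a silyl dienol ether arm on C8 and a 2-alkenyl-1,3-dioxolane (masked acrolein) on C9. It is assembled from cyclohex-2-enone by asymmetric conjugate addition and an intramolecular Hosomi–Sakurai reaction.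

Key step: step 12

Remark 1: atoms are numbered as in ent-gibberellane, and α and β are used as in the customary gibberellin drawing (3β-hydroxyl, 5β-H, 9β-H, 6β-carboxyl, 4α-carboxyl, formyl group α on C10). Ring A = C1–C5 and C10, ring B = C5, C6, C8, C9, C10, ring C = C8, C9, C11–C14, ring D = C8, C13–C16.
Remark 2: the target is addressed as the open 20-oxo 7,19-diacid that is drawn; it may equilibrate with its 19,20-lactol.
Remark 3: the (R)-BINAP rhodium catalyst is assumed to give the 5R centre of 7, by analogy with its established sense on cyclohex-2-enone.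

Step 1
Reactants: 1 cyclohex-2-en-1-one; 2 tert-butyl(2-iodoethoxy)dimethylsilane
Product: 3 rac-6-{2-[(tert-butyldimethylsilyl)oxy]ethyl}cyclohex-2-en-1-one
Conditions: LiN(iPr)2, THF, −78 °C; then 2, HMPA, −78 to −20 °C
Reagents that add atoms: none
Why: Kinetic deprotonation at C6 gives the cross-conjugated lithium dienolate, which should be C-alkylated by the primary iodide (enolate alkylation); the new α-centre is racemic and base-labile and is settled in step 3.

Step 2
Reactants: 4 (2-bromoprop-2-en-1-yl)trimethylsilane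
Product: 5 trimethyl[2-(4,4,5,5-tetramethyl-1,3,2-dioxaborolan-2-yl)prop-2-en-1-yl]silane
Conditions: t-BuLi (2 equiv), Et2O, −78 °C; then 2-isopropoxy-4,4,5,5-tetramethyl-1,3,2-dioxaborolane, −78 °C to rt
Reagents that add atoms: 2-isopropoxy-4,4,5,5-tetramethyl-1,3,2-dioxaborolane, CC(C)OB1OC(C)(C)C(C)(C)O1
Why: Bromine–lithium exchange gives the alkenyllithium, which should be trapped by the borate ester (borylation of an organolithium) without touching the allylsilane.

Step 3
Reactants: 3 rac-6-{2-[(tert-butyldimethylsilyl)oxy]ethyl}cyclohex-2-en-1-one; 5 trimethyl[2-(4,4,5,5-tetramethyl-1,3,2-dioxaborolan-2-yl)prop-2-en-1-yl]silane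
Product: 7 (2S,5R)-2-{2-[(tert-butyldimethylsilyl)oxy]ethyl}-5-[3-(trimethylsilyl)prop-1-en-2-yl]cyclohexan-1-one, via cis ketone 6 (not isolated)
Conditions: [Rh(OH)((R)-BINAP)]2 (3 mol %), KOH (0.5 equiv), 1,4-dioxane/H2O 10:1, 40 °C; then K2CO3 (0.2 equiv), MeOH, rt
Reagents that add atoms: none
Why: The rhodium-catalysed asymmetric 1,4-addition of an alkenylboronate to a cyclic enone (Hayashi–Miyaura reaction) should set C13 as 5R under ligand control for both enantiomers of 3, because the racemic centre is remote from the reacting β-carbon, and base equilibration of the enolisable α-centre should then convert the cis epimer 6 into the diequatorial trans-2,5 isomer 7 (C9), residual 6 being recycled through the same equilibration.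

Step 4
Reactants: 7 (2S,5R)-2-{2-[(tert-butyldimethylsilyl)oxy]ethyl}-5-[3-(trimethylsilyl)prop-1-en-2-yl]cyclohexan-1-one
Product: 8 methyl 2-[(2S,5R)-2-{2-[(tert-butyldimethylsilyl)oxy]ethyl}-5-[3-(trimethylsilyl)prop-1-en-2-yl]cyclohexylidene]acetate (E/Z mixture)
Conditions: (MeO)2P(O)CH2CO2Me, NaH, THF, 0 to 65 °C
Reagents that add atoms: trimethyl phosphonoacetate, COC(=O)CP(=O)(OC)OC
Why: Horner–Wadsworth–Emmons olefination of the ketone should give the exocyclic unsaturated ester carrying C6 and C7; no stereocentre is formed, both alkene isomers serve, and the aprotic conditions should leave the trans ring substitution intact.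

Step 5
Reactants: 8 methyl 2-[(2S,5R)-2-{2-[(tert-butyldimethylsilyl)oxy]ethyl}-5-[3-(trimethylsilyl)prop-1-en-2-yl]cyclohexylidene]acetate
Product: 9 methyl 2-[(1S,2S,5R)-2-{2-[(tert-butyldimethylsilyl)oxy]ethyl}-6-methylidenebicyclo[3.2.1]octan-1-yl]acetate
Conditions: TiCl4, CH2Cl2, −78 °C; aq. NaHCO3
Reagents that add atoms: none
Why: Intramolecular Hosomi–Sakurai conjugate addition: in the diaxial conformer (favoured by allylic 1,3-strain with the exocyclic alkene) the γ-carbon of the allylsilane (C15) should attack the activated β-carbon C8 from the axial C13 arm, closing ring D as a bicyclo[3.2.1]octane, creating quaternary C8 with the new bridge necessarily cis to C13 and therefore anti to the C9 side chain, and releasing the 16-methylidene by loss of silicon.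

Step 6
Reactants: 9 methyl 2-[(1S,2S,5R)-2-{2-[(tert-butyldimethylsilyl)oxy]ethyl}-6-methylidenebicyclo[3.2.1]octan-1-yl]acetate
Product: 10 methyl 2-[(1S,2S,5R)-2-(2-hydroxyethyl)-6-methylidenebicyclo[3.2.1]octan-1-yl]acetate
Conditions: HF·pyridine, THF, 0 °C to rt
Reagents that add atoms: none
Why: Fluoride cleavage of the primary silyl ether (desilylation) should free the alcohol without affecting ester, alkene or stereocentres.

Step 7
Reactants: 10 methyl 2-[(1S,2S,5R)-2-(2-hydroxyethyl)-6-methylidenebicyclo[3.2.1]octan-1-yl]acetate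
Product: 11 methyl 2-[(1S,2S,5R)-6-methylidene-2-(2-oxoethyl)bicyclo[3.2.1]octan-1-yl]acetate
Conditions: Dess–Martin periodinane, CH2Cl2, rt
Reagents that add atoms: none
Why: Dess–Martin oxidation should convert the primary alcohol into the aldehyde under neutral conditions that spare the exocyclic alkene.

Step 8
Reactants: 11 methyl 2-[(1S,2S,5R)-6-methylidene-2-(2-oxoethyl)bicyclo[3.2.1]octan-1-yl]acetate
Product: 12 methyl 2-[(1S,2R,5R)-6-methylidene-2-(3-oxoprop-1-en-2-yl)bicyclo[3.2.1]octan-1-yl]acetate
Conditions: 37% aq. HCHO, pyrrolidine (10 mol %), EtCO2H (10 mol %), i-PrOH, 45 °C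
Reagents that add atoms: formaldehyde, C=O
Why: Amine-catalysed Mannich condensation–elimination (α-methylenation of an aldehyde) should install C1 as the methylidene of the α-substituted acrolein; the enamine forms only at C10, so C9 is not touched (its descriptor changes only by priority).

Step 9
Reactants: 12 methyl 2-[(1S,2R,5R)-6-methylidene-2-(3-oxoprop-1-en-2-yl)bicyclo[3.2.1]octan-1-yl]acetate
Product: 13 methyl 2-[(1S,2R,5R)-2-[1-(1,3-dioxolan-2-yl)ethenyl]-6-methylidenebicyclo[3.2.1]octan-1-yl]acetate
Conditions: (Me3SiOCH2)2, Me3SiOTf (2 mol %), CH2Cl2, −78 °C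
Reagents that add atoms: 1,2-bis(trimethylsilyloxy)ethane, C[Si](C)(C)OCCO[Si](C)(C)C
Why: Silyl-triflate-catalysed acetalisation with the bis-silyl ether of glycol should give the enal dioxolane without conjugate addition; the acetal masks C20 for the later hydride reduction and is the cation precursor of the key step.

Step 10
Reactants: 14 ethyl 2-(ethoxymethylidene)-3-oxobutanoate
Product: 15 ethyl 3-[(tert-butyldimethylsilyl)oxy]-2-(ethoxymethylidene)but-3-enoate
Conditions: t-BuMe2SiOTf, Et3N, CH2Cl2, 0 °C
Reagents that add atoms: tert-butyldimethylsilyl trifluoromethanesulfonate, CC(C)(C)[Si](C)(C)OS(=O)(=O)C(F)(F)F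
Why: Soft enolisation of the methyl ketone (silyl enol ether formation) should give the 3-siloxy diene while the only acidic C–H of 14 is consumed, so that no base is needed later at the stage of the acidic C6–H.

Step 11
Reactants: 13 methyl 2-[(1S,2R,5R)-2-[1-(1,3-dioxolan-2-yl)ethenyl]-6-methylidenebicyclo[3.2.1]octan-1-yl]acetate; 15 ethyl 3-[(tert-butyldimethylsilyl)oxy]-2-(ethoxymethylidene)but-3-enoate
Product: 16 1-ethyl 5-methyl (2Z)-2-{1-[(tert-butyldimethylsilyl)oxy]ethenyl}-4-{2-[1-(1,3-dioxolan-2-yl)ethenyl]-6-methylidenebicyclo[3.2.1]octan-1-yl}pent-2-enedioate (bicycle as in 13; epimers at C6)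
Conditions: LiN(iPr)2, THF, −78 °C; then 15, −78 to 0 °C; AcOH
Reagents that add atoms: none
Why: The lithium ester enolate (C6) should add to the β-carbon of the β-ethoxyacrylate and expel ethoxide (conjugate addition–elimination, nucleophilic vinylic substitution); the delocalised product anion lets the C4=C5 alkene settle with the bulky C6 group trans to C3, and C6 arises as a base-labile epimeric centre that is fixed only in step 15.

Step 12
Reactants: 16 1-ethyl 5-methyl (2Z)-2-{1-[(tert-butyldimethylsilyl)oxy]ethenyl}-4-{2-[1-(1,3-dioxolan-2-yl)ethenyl]-6-methylidenebicyclo[3.2.1]octan-1-yl}pent-2-enedioate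
Product: 17 19-ethyl 7-methyl 3-[(tert-butyldimethylsilyl)oxy]-20,20-(ethane-1,2-diyldioxy)-18-norgibberella-3,16-diene-7,19-dioate (5β-H; 9β-H; acetal carbon α on C10; C6 epimers; 6β drawn)
Conditions: Me3SiOTf (20 mol %), 2,6-di-tert-butyl-4-methylpyridine (25 mol %), CH2Cl2, −78 to −40 °C
Reagents that add atoms: none
Why: The silyl triflate should ionise the dioxolane to a 2-substituted alkoxyallyl cation (C1=C10–C20=O+), which is trapped by the tethered 2-siloxy diene in a concerted but asynchronous [4+2] cycloaddition (C1–C2 leading, C5–C10 following), after which the pendant silyloxyethoxy group recloses the dioxolane and returns the catalyst. The closest known reaction type is the cationic (ionic) Diels–Alder reaction of 2-alkenyl-1,3-dioxolanes in its intramolecular form, related to Lewis-acid-mediated intramolecular double Michael additions of silyl dienol ethers. Ring B (five-membered) closes in the type 1 intramolecular mode across the three-atom tether C6–C8–C9 (a nona-1,3,8-triene giving a hydrindane), and ring A (six-membered) is the cyclohexene formed by the cycloaddition itself. C10 is controlled by the C9 stereocentre, the diene reaching the dienophile face that places C1 on the side of H9 and C20 on the side of C11 of ring C; C5 is controlled by the alkene geometry (C6 trans to C3) together with the endo placement of the C20 oxocarbenium under the diene, which gives the trans A/B fusion. The step needs para regiochemistry, secured by the match of the nucleophilic enol-ether terminus C2 with the cation terminus C1 and by the short tether, and endo and facial selectivity, secured by the low-temperature cationic conditions and the rigid bicyclo[3.2.1]octane.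

Step 13
Reactants: 17 19-ethyl 7-methyl 3-[(tert-butyldimethylsilyl)oxy]-20,20-(ethane-1,2-diyldioxy)-18-norgibberella-3,16-diene-7,19-dioate
Product: 18 19-ethyl 7-methyl 20,20-(ethane-1,2-diyldioxy)-3-oxogibberell-16-ene-7,19-dioate (4β-methyl; 4α-ester; C6 epimers; 6β drawn)
Conditions: Bu4NF (anhydrous), MeI, THF, −20 to 0 °C
Reagents that add atoms: iodomethane, CI
Why: Fluoride should unmask the β-keto ester enolate, which is C-methylated (enolate alkylation) from the β face, anti to the axial C10 acetal substituent, so that C19 ends up axial and α and the new methyl C18 is β.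

Step 14
Reactants: 18 19-ethyl 7-methyl 20,20-(ethane-1,2-diyldioxy)-3-oxogibberell-16-ene-7,19-dioate
Product: 19 19-ethyl 7-methyl 20,20-(ethane-1,2-diyldioxy)-3β-hydroxygibberell-16-ene-7,19-dioate (C6 epimers; 6β drawn)
Conditions: LiBH(s-Bu)3, THF, −78 °C
Reagents that add atoms: none
Why: The bulky trialkylborohydride should attack the C3 ketone along the equatorial trajectory (hindered-hydride ketone reduction), giving the axial 3β-alcohol, while esters and acetal are inert at this temperature.

Step 15
Reactants: 19 19-ethyl 7-methyl 20,20-(ethane-1,2-diyldioxy)-3β-hydroxygibberell-16-ene-7,19-dioate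
Product: 21 3β-hydroxy-20-oxogibberell-16-ene-7,19-dioic acid (the target gibberellin), via oxo diester 20 (not isolated)
Conditions: 2 M HCl, THF, rt; then KOH, MeOH, 50 °C; then H2O, 65 °C; then H3O+
Reagents that add atoms: water, O; potassium hydroxide, [K+].[OH-]
Why: Acetal hydrolysis should free the C20 aldehyde, after which base equilibrates the enolisable C7 ester at C6 to the more stable 6β configuration (trans to C4) and saponifies both esters, the hindered C19 ester being cleaved with assistance of the neighbouring aldehyde hydrate (ester saponification with thermodynamic epimerisation).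

**Compound list**

1 | cyclohex-2-en-1-one | O=C1C=CCCC1 | starting material
2 | tert-butyl(2-iodoethoxy)dimethylsilane | CC(C)(C)[Si](C)(C)OCCI | starting material
3 | rac-6-{2-[(tert-butyldimethylsilyl)oxy]ethyl}cyclohex-2-en-1-one | O=C1C=CCCC1CCO[Si](C)(C)C(C)(C)C | intermediate
4 | (2-bromoprop-2-en-1-yl)trimethylsilane | C=C(Br)C[Si](C)(C)C | starting material
5 | trimethyl[2-(4,4,5,5-tetramethyl-1,3,2-dioxaborolan-2-yl)prop-2-en-1-yl]silane | C=C(C[Si](C)(C)C)B1OC(C)(C)C(C)(C)O1 | intermediate
6 | (2R,5R)-2-{2-[(tert-butyldimethylsilyl)oxy]ethyl}-5-[3-(trimethylsilyl)prop-1-en-2-yl]cyclohexan-1-one (cis) | O=C1C[C@H](C(=C)C[Si](C)(C)C)CC[C@@H]1CCO[Si](C)(C)C(C)(C)C | intermediate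
7 | (2S,5R)-2-{2-[(tert-butyldimethylsilyl)oxy]ethyl}-5-[3-(trimethylsilyl)prop-1-en-2-yl]cyclohexan-1-one (trans) | O=C1C[C@H](C(=C)C[Si](C)(C)C)CC[C@H]1CCO[Si](C)(C)C(C)(C)C | intermediate
8 | methyl 2-[(2S,5R)-2-{2-[(tert-butyldimethylsilyl)oxy]ethyl}-5-[3-(trimethylsilyl)prop-1-en-2-yl]cyclohexylidene]acetate (E/Z mixture) | COC(=O)C=C1C[C@H](C(=C)C[Si](C)(C)C)CC[C@H]1CCO[Si](C)(C)C(C)(C)C | intermediate
9 | methyl 2-[(1S,2S,5R)-2-{2-[(tert-butyldimethylsilyl)oxy]ethyl}-6-methylidenebicyclo[3.2.1]octan-1-yl]acetate | C=C1C[C@]2(CC(=O)OC)C[C@H]1CC[C@H]2CCO[Si](C)(C)C(C)(C)C | intermediate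
10 | methyl 2-[(1S,2S,5R)-2-(2-hydroxyethyl)-6-methylidenebicyclo[3.2.1]octan-1-yl]acetate | C=C1C[C@]2(CC(=O)OC)C[C@H]1CC[C@H]2CCO | intermediate
11 | methyl 2-[(1S,2S,5R)-6-methylidene-2-(2-oxoethyl)bicyclo[3.2.1]octan-1-yl]acetate | C=C1C[C@]2(CC(=O)OC)C[C@H]1CC[C@H]2CC=O | intermediate
12 | methyl 2-[(1S,2R,5R)-6-methylidene-2-(3-oxoprop-1-en-2-yl)bicyclo[3.2.1]octan-1-yl]acetate | C=C1C[C@]2(CC(=O)OC)C[C@H]1CC[C@H]2C(=C)C=O | intermediate
13 | methyl 2-[(1S,2R,5R)-2-[1-(1,3-dioxolan-2-yl)ethenyl]-6-methylidenebicyclo[3.2.1]octan-1-yl]acetate | C=C1C[C@]2(CC(=O)OC)C[C@H]1CC[C@H]2C(=C)C3OCCO3 | intermediate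
14 | ethyl 2-(ethoxymethylidene)-3-oxobutanoate | CCOC=C(C(C)=O)C(=O)OCC | starting material
15 | ethyl 3-[(tert-butyldimethylsilyl)oxy]-2-(ethoxymethylidene)but-3-enoate | CCOC=C(C(=C)O[Si](C)(C)C(C)(C)C)C(=O)OCC | intermediate
16 | 1-ethyl 5-methyl (2Z)-2-{1-[(tert-butyldimethylsilyl)oxy]ethenyl}-4-{2-[1-(1,3-dioxolan-2-yl)ethenyl]-6-methylidenebicyclo[3.2.1]octan-1-yl}pent-2-enedioate (C6 epimers) | C=C1C[C@]2(C(C(=O)OC)/C=C(/C(=C)O[Si](C)(C)C(C)(C)C)C(=O)OCC)C[C@H]1CC[C@H]2C(=C)C3OCCO3 | intermediate
17 | 19-ethyl 7-methyl 3-[(tert-butyldimethylsilyl)oxy]-20,20-(ethane-1,2-diyldioxy)-18-norgibberella-3,16-diene-7,19-dioate (C6 epimers; 6β drawn) | C=C1C[C@]23C[C@H]1CC[C@H]2[C@]1(C4OCCO4)CCC(O[Si](C)(C)C(C)(C)C)=C(C(=O)OCC)[C@H]1[C@@H]3C(=O)OC | intermediate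
18 | 19-ethyl 7-methyl 20,20-(ethane-1,2-diyldioxy)-3-oxogibberell-16-ene-7,19-dioate (C6 epimers; 6β drawn) | C=C1C[C@]23C[C@H]1CC[C@H]2[C@]1(C4OCCO4)CCC(=O)[C@@](C)(C(=O)OCC)[C@H]1[C@@H]3C(=O)OC | intermediate
19 | 19-ethyl 7-methyl 20,20-(ethane-1,2-diyldioxy)-3β-hydroxygibberell-16-ene-7,19-dioate (C6 epimers; 6β drawn) | C=C1C[C@]23C[C@H]1CC[C@H]2[C@]1(C4OCCO4)CC[C@H](O)[C@@](C)(C(=O)OCC)[C@H]1[C@@H]3C(=O)OC | intermediate
20 | 19-ethyl 7-methyl 3β-hydroxy-20-oxogibberell-16-ene-7,19-dioate (C6 epimers; 6β drawn) | C=C1C[C@]23C[C@H]1CC[C@H]2[C@]1(C=O)CC[C@H](O)[C@@](C)(C(=O)OCC)[C@H]1[C@@H]3C(=O)OC | intermediate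
21 | 3β-hydroxy-20-oxogibberell-16-ene-7,19-dioic acid (the target gibberellin) | C=C1C[C@]23C[C@H]1CC[C@H]2[C@]1(C=O)CC[C@H](O)[C@@](C)(C(=O)O)[C@H]1[C@@H]3C(=O)O | target

**Totals.** Total step count: 15. Longest linear sequence: 13 steps (1, 3–9, 11–15).

**Steps most likely to fail**

Step 12. The cationic cycloaddition may proceed with insufficient endo or facial selectivity (cis-fused or C10-epimeric ring system), or the silyl dienol ether may be protodesilylated before the second bond closes. The fallback is a neutral thermal cycloaddition of the free enal, with the acetal reinstalled afterwards. It sets out from 16: the dioxolane alone is removed with Et3SiOTf and 2,4,6-trimethylpyridine in CH2Cl2 followed by water, conditions basic enough to spare the silyl dienol ether, giving the enal with intact silyl dienol ether F1. Heating F1 in toluene (110 °C) should effect the uncatalysed intramolecular Diels–Alder reaction to the angular aldehyde F2. Treatment of F2 with (Me3SiOCH2)2 and catalytic Me3SiOTf at −78 °C re-forms the dioxolane, and the route is rejoined at 17.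

Step 11. The donor-substituted β-ethoxyacrylate 15 may be too weak an acceptor for the hindered lithium enolate, so that proton transfer or acylation at the ester of 15 competes with conjugate addition–elimination. The fallback replaces the lithium enolate by a silicon-mediated, Lewis-base-catalysed Mukaiyama–Michael addition of the group-transfer type, which leaves the acid-sensitive dioxolane untouched. It sets out from 13: LiN(iPr)2 and then Me3SiCl (THF, −78 °C) convert the ester into the trimethylsilyl ketene acetal F3. F3 is combined with 15 and catalytic Bu4NOAc in THF at 0 °C to rt, where the acetate-activated ketene acetal should add to C5 of the acrylate and the adduct should then lose ethoxytrimethylsilane. The route is rejoined at 16.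

Step 5. The simple unsaturated ester may be too weak an acceptor to be attacked at its fully substituted β-carbon, so that protodesilylation of the allylsilane outruns ring closure. The fallback raises the acceptor to the enal and restores the ester oxidation level afterwards. It sets out from 8: i-Bu2AlH (CH2Cl2, −78 °C) gives the allylic alcohol F4, and MnO2 (CH2Cl2, rt) oxidises it to the enal F5. TiCl4 at −78 °C should then close ring D by the same intramolecular Hosomi–Sakurai addition, five-membered ring closure at C8 being preferred over attack at the aldehyde carbon, to give the bicyclic aldehyde F6. Pinnick oxidation (NaClO2, NaH2PO4, 2-methylbut-2-ene, t-BuOH/H2O) gives the acid F7, and Me3SiCHN2 in MeOH/toluene returns the route at 9.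

**Further compounds**

F1 | step 12 | 1-ethyl 5-methyl (2Z)-2-{1-[(tert-butyldimethylsilyl)oxy]ethenyl}-4-[6-methylidene-2-(3-oxoprop-1-en-2-yl)bicyclo[3.2.1]octan-1-yl]pent-2-enedioate | C=C1C[C@]2(C(C(=O)OC)/C=C(/C(=C)O[Si](C)(C)C(C)(C)C)C(=O)OCC)C[C@H]1CC[C@H]2C(=C)C=O
F2 | step 12 | 19-ethyl 7-methyl 3-[(tert-butyldimethylsilyl)oxy]-20-oxo-18-norgibberella-3,16-diene-7,19-dioate | C=C1C[C@]23C[C@H]1CC[C@H]2[C@]1(C=O)CCC(O[Si](C)(C)C(C)(C)C)=C(C(=O)OCC)[C@H]1[C@@H]3C(=O)OC
F3 | step 11 | ({2-[2-[1-(1,3-dioxolan-2-yl)ethenyl]-6-methylidenebicyclo[3.2.1]octan-1-yl]-1-methoxyethenyl}oxy)trimethylsilane | C=C1C[C@]2(C=C(OC)O[Si](C)(C)C)C[C@H]1CC[C@H]2C(=C)C3OCCO3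
F4 | step 5 | 2-[(2S,5R)-2-{2-[(tert-butyldimethylsilyl)oxy]ethyl}-5-[3-(trimethylsilyl)prop-1-en-2-yl]cyclohexylidene]ethan-1-ol | OCC=C1C[C@H](C(=C)C[Si](C)(C)C)CC[C@H]1CCO[Si](C)(C)C(C)(C)C
F5 | step 5 | 2-[(2S,5R)-2-{2-[(tert-butyldimethylsilyl)oxy]ethyl}-5-[3-(trimethylsilyl)prop-1-en-2-yl]cyclohexylidene]acetaldehyde | O=CC=C1C[C@H](C(=C)C[Si](C)(C)C)CC[C@H]1CCO[Si](C)(C)C(C)(C)C
F6 | step 5 | 2-[(1S,2S,5R)-2-{2-[(tert-butyldimethylsilyl)oxy]ethyl}-6-methylidenebicyclo[3.2.1]octan-1-yl]acetaldehyde | C=C1C[C@]2(CC=O)C[C@H]1CC[C@H]2CCO[Si](C)(C)C(C)(C)C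
F7 | step 5 | 2-[(1S,2S,5R)-2-{2-[(tert-butyldimethylsilyl)oxy]ethyl}-6-methylidenebicyclo[3.2.1]octan-1-yl]acetic acid | C=C1C[C@]2(CC(=O)O)C[C@H]1CC[C@H]2CCO[Si](C)(C)C(C)(C)C
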